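The ring is cut into two three-carbon units, C6–C1–C2 (tertiary carbinol and side chain) and C3–C4–C5. At the oxidation level of a 4-alkyl-4-silyloxycyclohexa-2,5-dienone the six-membered ring has a mirror plane through C1 and C4, and the key step exploits this hidden symmetry. The dianion of dimethyl (2-oxopropyl)phosphonate joins an achiral 2-alkyl-2-silyloxymalonaldehyde by aldol addition (C5–C6) and ring-closing Horner–Wadsworth–Emmons olefination (C2=C3) in one operation, with dehydration in the same flask. Enantioselective conjugate reduction of one enone arm, α-hydroxylation and carbonyl reduction then set C1, C5 and C4 in turn.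

Key step: step 5

Remark: ring atoms are numbered as in the final triol (C1 tertiary carbinol, C2=C3, C4 and C5 secondary carbinols, C6 methylene); compound names follow their own nomenclature numbering.

Step 1
Reactants: 1 (E)-hex-1-en-1-ylboronic acid; 2 1,11-dibromoundecane (4 equiv)
Product: 3 (E)-17-bromoheptadec-5-ene
Conditions: Pd(OAc)2 (cat.), P(t-Bu)2Me (cat.), KOt-Bu, t-amyl alcohol, rt
Reagents that add atoms: none
Why: Suzuki–Miyaura coupling of a primary alkyl bromide with an alkenylboronic acid under an electron-rich trialkylphosphine–palladium catalyst should retain the E geometry, and the excess of 2 restricts reaction to one C–Br bond.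

Step 2
Reactants: 3 (E)-17-bromoheptadec-5-ene; 4 diethyl 2-oxomalonate
Product: 6 diethyl 2-[(E)-heptadec-12-en-1-yl]-2-hydroxymalonate, via Grignard reagent 5 (not isolated)
Conditions: Mg, THF, 50 °C; then add to 4, THF, −78 °C; aq. NH4Cl
Reagents that add atoms: none
Why: Grignard addition to the central keto group of the vicinal tricarbonyl compound, by far its most electrophilic carbonyl, should give the tertiary alcohol while the esters survive at −78 °C.

Step 3
Reactants: 6 diethyl 2-[(E)-heptadec-12-en-1-yl]-2-hydroxymalonate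
Product: 7 diethyl 2-[(tert-butyldimethylsilyl)oxy]-2-[(E)-heptadec-12-en-1-yl]malonate
Conditions: TBSOTf, 2,6-lutidine, CH2Cl2, 0 °C → rt
Reagents that add atoms: tert-butyldimethylsilyl trifluoromethanesulfonate, CC(C)(C)[Si](C)(C)OS(=O)(=O)C(F)(F)F
Why: A silyl triflate with a hindered pyridine base silylates even congested tertiary alcohols (silyl ether protection), and the bulky silyl group is chosen to slow later silyl migration.

Step 4
Reactants: 7 diethyl 2-[(tert-butyldimethylsilyl)oxy]-2-[(E)-heptadec-12-en-1-yl]malonate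
Product: 8 2-[(tert-butyldimethylsilyl)oxy]-2-[(E)-heptadec-12-en-1-yl]propanedial
Conditions: i-Bu2AlH (2.2 equiv), CH2Cl2, −78 °C; aq. potassium sodium tartrate
Reagents that add atoms: none
Why: Partial ester reduction with a dialkylaluminium hydride: each α-silyloxy ester should stop at the aluminium hemiacetal at −78 °C and release the aldehyde only on work-up, and the product has no α-hydrogen to enolise.

Step 5
Reactants: 8 2-[(tert-butyldimethylsilyl)oxy]-2-[(E)-heptadec-12-en-1-yl]propanedial; 9 dimethyl (2-oxopropyl)phosphonate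
Product: 14 4-[(tert-butyldimethylsilyl)oxy]-4-[(E)-heptadec-12-en-1-yl]cyclohexa-2,5-dien-1-one, via phosphonate dianion 10 (not isolated), via open-chain aldolate 11 (not isolated), via cyclic alkoxide 12 (not isolated), via mesylate 13 (not isolated)
Conditions: 9, LiN(i-Pr)2 (2.1 equiv), THF, −78 → 0 °C; add to 8, THF, −78 → 0 °C; then MsCl, Et3N, 0 °C → rt
Reagents that add atoms: none
Why: The dianion 10 attacks one aldehyde of 8 through its terminal, more basic carbanion (aldol addition, forming the C5–C6 bond of the final ring), which leaves the phosphonate-stabilised carbanion of 11 intact. On warming, that carbanion closes the six-membered ring onto the second aldehyde by intramolecular Horner–Wadsworth–Emmons olefination (forming C2=C3; a 6-(enolendo)-exo-trig closure in which the ring enforces the cis alkene), and mesylation with E1cB elimination removes the aldol oxygen to give the symmetric dienone. The closest known reaction type is γ-functionalisation of a β-ketophosphonate dianion followed by ring-closing Horner–Wadsworth–Emmons reaction to a cyclohexenone. The carbinol and quaternary stereocentres of 11–13 are transient and form as mixtures, because elimination makes the product achiral, so no stereocontrol is needed here. The step needs γ- before α-reactivity of the dianion and a single intermolecular addition per dialdehyde: the first is inherent to the dianion, the second is secured by adding 10 to 8 at −78 °C so that ring closure outruns a second addition, while the quaternary α-carbon of 8 excludes enolisation.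

Step 6
Reactants: 14 4-[(tert-butyldimethylsilyl)oxy]-4-[(E)-heptadec-12-en-1-yl]cyclohexa-2,5-dien-1-one
Product: 15 (R)-4-[(tert-butyldimethylsilyl)oxy]-4-[(E)-heptadec-12-en-1-yl]cyclohex-2-en-1-one
Conditions: Cu(OAc)2·H2O (cat.), DTBM-SEGPHOS (one antipode, cat.), (EtO)2MeSiH, t-BuOH, toluene, 0 °C
Reagents that add atoms: none
Why: Ligand-bound copper hydride adds hydride to the β-carbon of one of the two enantiotopic enone arms of the achiral dienone (catalytic asymmetric conjugate reduction used as a desymmetrisation), so the chiral bisphosphine alone sets the quaternary stereocentre; the antipode that delivers the R enone is used, and t-BuOH protonates the copper enolate.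

Step 7
Reactants: 15 (R)-4-[(tert-butyldimethylsilyl)oxy]-4-[(E)-heptadec-12-en-1-yl]cyclohex-2-en-1-one
Product: 17 (4R,6R)-4-[(tert-butyldimethylsilyl)oxy]-4-[(E)-heptadec-12-en-1-yl]-6-hydroxycyclohex-2-en-1-one, via potassium dienolate 16 (not isolated)
Conditions: KN(SiMe3)2, THF, −78 °C; 2-(phenylsulfonyl)-3-phenyloxaziridine, −78 °C; aq. NH4Cl
Reagents that add atoms: 2-(phenylsulfonyl)-3-phenyloxaziridine, O=S(=O)(c1ccccc1)N1OC1c1ccccc1
Why: Davis enolate oxidation: deprotonation can occur only at C6 because C4 is quaternary, and the oxaziridine should approach the dienolate anti to the pseudoaxial silyloxy group at C4 (1,3-induction, the chain lying pseudoequatorial), giving the 4,6-trans hydroxy ketone.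

Step 8
Reactants: 17 (4R,6R)-4-[(tert-butyldimethylsilyl)oxy]-4-[(E)-heptadec-12-en-1-yl]-6-hydroxycyclohex-2-en-1-one
Product: 18 (1R,2R,5R)-5-[(tert-butyldimethylsilyl)oxy]-5-[(E)-heptadec-12-en-1-yl]cyclohex-3-ene-1,2-diol
Conditions: NaBH4, CeCl3·7H2O, MeOH, −78 °C
Reagents that add atoms: none
Why: Luche reduction: 1,2-selective axial hydride delivery to the half-chair with equatorial chain and equatorial C6 hydroxyl should place the new hydroxyl trans to the adjacent one and cis to the silyloxy group.

Step 9
Reactants: 18 (1R,2R,5R)-5-[(tert-butyldimethylsilyl)oxy]-5-[(E)-heptadec-12-en-1-yl]cyclohex-3-ene-1,2-diol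
Product: 19 (1R,4R,5R)-1-[(E)-heptadec-12-en-1-yl]cyclohex-2-ene-1,4,5-triol
Conditions: Bu4NF, THF, rt
Reagents that add atoms: none
Why: Fluoride-mediated desilylation should cleave the tertiary silyl ether under non-acidic conditions that leave the tertiary allylic alcohol, the allylic diol and the chain alkene untouched.

Compound list
1 | (E)-hex-1-en-1-ylboronic acid | CCCC/C=C/B(O)O | starting material
2 | 1,11-dibromoundecane | BrCCCCCCCCCCCBr | starting material
3 | (E)-17-bromoheptadec-5-ene | CCCC/C=C/CCCCCCCCCCCBr | intermediate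
4 | diethyl 2-oxomalonate | CCOC(=O)C(=O)C(=O)OCC | starting material
5 | (E)-heptadec-12-en-1-ylmagnesium bromide (Grignard reagent) | CCCC/C=C/CCCCCCCCCCC[Mg]Br | intermediate
6 | diethyl 2-[(E)-heptadec-12-en-1-yl]-2-hydroxymalonate | CCCC/C=C/CCCCCCCCCCCC(O)(C(=O)OCC)C(=O)OCC | intermediate
7 | diethyl 2-[(tert-butyldimethylsilyl)oxy]-2-[(E)-heptadec-12-en-1-yl]malonate | CCCC/C=C/CCCCCCCCCCCC(O[Si](C)(C)C(C)(C)C)(C(=O)OCC)C(=O)OCC | intermediate
8 | 2-[(tert-butyldimethylsilyl)oxy]-2-[(E)-heptadec-12-en-1-yl]propanedial | CCCC/C=C/CCCCCCCCCCCC(O[Si](C)(C)C(C)(C)C)(C=O)C=O | intermediate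
9 | dimethyl (2-oxopropyl)phosphonate | CC(=O)CP(=O)(OC)OC | starting material
10 | dilithium dianion of dimethyl (2-oxopropyl)phosphonate (phosphonate dianion) | [Li+].[Li+].C=C([O-])[CH-]P(=O)(OC)OC | intermediate
11 | open-chain aldolate: dilithium salt of dimethyl [(17E)-5-[(tert-butyldimethylsilyl)oxy]-5-formyl-4-hydroxy-2-oxodocos-17-en-1-yl]phosphonate (mixture of stereoisomers) | CCCC/C=C/CCCCCCCCCCCC(O[Si](C)(C)C(C)(C)C)(C=O)C([O-])CC(=O)[CH-]P(=O)(OC)OC.[Li+].[Li+] | intermediate
12 | cyclic alkoxide: lithium salt of 4-[(tert-butyldimethylsilyl)oxy]-4-[(E)-heptadec-12-en-1-yl]-5-hydroxycyclohex-2-en-1-one (mixture of stereoisomers) | CCCC/C=C/CCCCCCCCCCCC1(O[Si](C)(C)C(C)(C)C)C=CC(=O)CC1[O-].[Li+] | intermediate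
13 | mesylate: 2-[(tert-butyldimethylsilyl)oxy]-2-[(E)-heptadec-12-en-1-yl]-5-oxocyclohex-3-en-1-yl methanesulfonate (mixture of stereoisomers) | CCCC/C=C/CCCCCCCCCCCC1(O[Si](C)(C)C(C)(C)C)C=CC(=O)CC1OS(C)(=O)=O | intermediate
14 | 4-[(tert-butyldimethylsilyl)oxy]-4-[(E)-heptadec-12-en-1-yl]cyclohexa-2,5-dien-1-one | CCCC/C=C/CCCCCCCCCCCC1(O[Si](C)(C)C(C)(C)C)C=CC(=O)C=C1 | intermediate
15 | (R)-4-[(tert-butyldimethylsilyl)oxy]-4-[(E)-heptadec-12-en-1-yl]cyclohex-2-en-1-one | CCCC/C=C/CCCCCCCCCCC[C@]1(O[Si](C)(C)C(C)(C)C)C=CC(=O)CC1 | intermediate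
16 | potassium (R)-4-[(tert-butyldimethylsilyl)oxy]-4-[(E)-heptadec-12-en-1-yl]cyclohexa-1,5-dien-1-olate (potassium dienolate) | CCCC/C=C/CCCCCCCCCCC[C@]1(O[Si](C)(C)C(C)(C)C)C=CC([O-])=CC1.[K+] | intermediate
17 | (4R,6R)-4-[(tert-butyldimethylsilyl)oxy]-4-[(E)-heptadec-12-en-1-yl]-6-hydroxycyclohex-2-en-1-one | CCCC/C=C/CCCCCCCCCCC[C@]1(O[Si](C)(C)C(C)(C)C)C=CC(=O)[C@H](O)C1 | intermediate
18 | (1R,2R,5R)-5-[(tert-butyldimethylsilyl)oxy]-5-[(E)-heptadec-12-en-1-yl]cyclohex-3-ene-1,2-diol | CCCC/C=C/CCCCCCCCCCC[C@]1(O[Si](C)(C)C(C)(C)C)C=C[C@@H](O)[C@H](O)C1 | intermediate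
19 | (1R,4R,5R)-1-[(E)-heptadec-12-en-1-yl]cyclohex-2-ene-1,4,5-triol | CCCC/C=C/CCCCCCCCCCC[C@]1(O)C=C[C@@H](O)[C@H](O)C1 | target

Total step count: 9. Longest linear sequence: 9 steps (1 or 2 to 19).

Steps most likely to fail

Step 5 (key step): retro-aldol fragmentation of the lithium aldolate, migration of the silyl group from the tertiary to the new secondary oxygen, or a second intermolecular aldol addition may outrun ring closure. Fallback: starting again from 8, a double Knoevenagel–Doebner-type condensation with 3-oxopentanedioic acid under buffered amine catalysis (piperidinium acetate, MeCN, rt → 60 °C) replaces the strongly basic dianion. Both aldehydes should add the doubly activated methylene carbons to give 5-[(tert-butyldimethylsilyl)oxy]-5-[(E)-heptadec-12-en-1-yl]-4,6-dihydroxy-2-oxocyclohexane-1,3-dicarboxylic acid F1, which should lose two molecules each of carbon dioxide and water on warming and so rejoin the route at 14.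

Step 6: discrimination between the two enantiotopic enone arms may be insufficient, or 1,2-reduction or further reduction of the remaining enone may compete. Fallback: from 14, biocatalytic desymmetrisation with a flavin-dependent ene-reductase of the Old Yellow Enzyme family (NADPH recycled with glucose and glucose dehydrogenase, phosphate buffer pH 7 with co-solvent, 30 °C), the enzyme being picked from a panel for the R sense. It should reduce one enone C=C only and return directly to 15; no new compound arises (F0).

Step 4: over-reduction of one ester to the primary alcohol, or early collapse of the aluminium hemiacetal, may occur. Fallback: from 7, exhaustive reduction with LiBH4 (THF, 0 °C → rt) to 2-[(tert-butyldimethylsilyl)oxy]-2-[(E)-heptadec-12-en-1-yl]propane-1,3-diol F2, then double Swern oxidation ((COCl)2, DMSO, Et3N, CH2Cl2, −78 °C) back to 8.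

Further compounds
F1 | step 5 | 5-[(tert-butyldimethylsilyl)oxy]-5-[(E)-heptadec-12-en-1-yl]-4,6-dihydroxy-2-oxocyclohexane-1,3-dicarboxylic acid | CCCC/C=C/CCCCCCCCCCCC1(O[Si](C)(C)C(C)(C)C)C(O)C(C(=O)O)C(=O)C(C(=O)O)C1O
F0 | step 6 | none | none
F2 | step 4 | 2-[(tert-butyldimethylsilyl)oxy]-2-[(E)-heptadec-12-en-1-yl]propane-1,3-diol | CCCC/C=C/CCCCCCCCCCCC(O[Si](C)(C)C(C)(C)C)(CO)CO
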